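A ratio carries this flask: nucleophile charged per product formed once the run stops. Here is what you have.

| setting | Friday's | midnight | winter |
|---|---|---|---|
| solid electrophile | 0.20 M | 0.20 M | 0.20 M |
| nucleophile | 0.20 M | 0.240 M | 0.310 M |
| remark | run made earlier |  |  |
| time |  | 12 min | 12 min |

- Friday's (time / min: solid electrophile / %, product / %): 2.00: 50.6, 41.7; 4.00: 25.2, 50.1; 6.00: 19.7, 49.8; 8.00: 19.5, 50.6

(each reading ± 0.5 percentage points)

- the numbers in the tables scatter by 0.5 percentage points (one standard deviation)
- at the start none of the solid electrophile is in solution
- what has only dissolved of solid electrophile counts as not reacted

* part of the solid electrophile that has reacted (what has only dissolved counts as not reacted) at the end, midnight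
* part of the solid electrophile that has reacted (what has only dissolved counts as not reacted) at the end, winter
* what raising the concentration of nucleophile from its lowest to its highest value here does to the part of the solid electrophile that has reacted (what has only dissolved counts as not reacted) (changes below 5 percentage points count as none) (it falls / no change / it rises)

Friday's product stands near 50.2% from 4.00 min on. That gives ν = 1.99, the nucleophile cost: nucleophile charged per product at the plateau. If nucleophile is the limiting reagent, the reacted part stops at a ceiling Y = charged nucleophile / (ν × charged solid electrophile). Your ceilings are 60.2% for midnight and 77.8% for winter, a rise of 18 percentage points, larger than the margin.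

Objection: perhaps the electrophile, not the nucleophile, stopped Friday's run. But the last solid reading, 19.5%, and the product leave 30.3% unaccounted for, about 0.0607 M dissolved and unreacted, so electrophile was still at hand. One run does not exclude a stalled equilibrium; you commit anyway.

Second objection: can winter's solid be delivered in time? Friday's last solid reading says 80.5% had left the solid by 8.00 min, more than winter's ceiling, and winter runs longer, 12 min, so you keep Y.

The forecast says 60% and 77.5%, with the trend "it rises", holding that “two nucleophile are consumed per electrophile, the second probably acting as base”. It counts a round two; you count the read 1.99.

The flask gives 60.0% and 77.1%, with the trend "it rises", a change of 17 points. At 12.0 min winter holds 0.152 M of protonated nucleophile beside 0.154 M of product. Put ν on that product: it claims 0.308 M of the 0.310 M charged and leaves 0.786% free, where the flask shows 1.04%.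

    electrophile + nucleophile ⇌ acid set free + product (K = 1.90, k = 1.15 M⁻¹ s⁻¹)
    nucleophile + acid set free ⇌ protonated nucleophile, settled at all times (K = 26000 M⁻¹)
    solid electrophile ⇌ electrophile, rate k3*(cs3 - [electrophile]) while solid is left; crystals form when [electrophile] > cs3 (solubility = 0.0630 M, k = 0.0143 s⁻¹)

Now take midnight's neighbour with 0.96 M of nucleophile. Y comes to 241%, above the charge, so solid electrophile becomes limiting and ν leaves 58.5% of the nucleophile free. That flask gives >99.9% reacted, with 58% free.

The numbers in the tables stem from a simulated flask with constants of no real substance; noise was put on by code.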